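(Readings and results are calculated on assumed constants; the scatter is artificial.)

**The easy step.** The flask asked about is the winter run itself, so "now" needed no reckoning: its last reading, at 150 min, is 25.1%.

| setting | winter | spring | flask |
|---|---|---|---|
| starting material | 0.010 M | 0.010 M | 0.010 M |
| reagent | 1.5 equiv | 3 equiv | 1.50 equiv |
| second substrate | 5 equiv | 5 equiv | 5.00 equiv |
| remark | the very flask that is asked about, followed so far | run made earlier |  |
| time |  |  | 2.5 h |

| run | time / min | target / % |
|---|---|---|
| winter | 8.00 | 13.3 |
| winter | 25.0 | 23.6 |
| winter | 40.0 | 27.0 |
| winter | 60.0 | 27.9 |
| winter | 90.0 | 27.5 |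
| winter | 120 | 26.2 |
| winter | 150 | 25.1 |
| spring | 1.00 | 5.2 |
| spring | 1.33 | 6.9 |
| spring | 2.00 | 9.4 |
| spring | 3.00 | 12.7 |
| spring | 5.00 | 18.2 |
| spring | 8.00 | 24.1 |
| spring | 12.0 | 29.7 |

(readings scatter by 0.3 percentage points)

- cedar: change nothing and wait 5.0 h more
- maple: at 2.5 h add reagent, 100% of the amount charged, then wait 5.0 h
- birch: at 2.5 h take out 90% of the target then present, then wait 5.0 h
- alder: at 2.5 h add starting material, 50.0% of the amount charged, then wait 5.0 h

- percentages count the starting material that a species holds: one homo dimer counts as two
- target that was removed still counts
- reactions considered so far: target <-> isomer of the product; starting material + reagent <-> target; second substrate + reagent <-> second product; 2 starting material -> homo dimer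
- additions bring no volume worth counting

- target, in percent of the starting material first charged, at 2.5 h
- the option that brings most further target ("none" if no option brings more than 2 percentage points) (cedar / maple / birch / alder / none)
- target present, with what was taken out counted in, in percent of the starting material first charged, after cedar
- target present, with what was taken out counted in, in percent of the starting material first charged, after birch

**The clock.** The first spring reading, 5.2% after 1.00 min, scaled from 3 equiv to 1.5 equiv of reagent, gave me a pseudo-first-order half-life of 26.7 min for starting material in the winter flask, with reagent held at its charge. Over 150 min that is 1.69 powers of ten of decay, leaving about 2.02%. Yet target read a peak of 27.9% at 60.0 min, then sagged.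

**The bet.** The step to target is written as reversible, so I bet on the way back rather than on a sink such as the homo dimer. My rule is the holding quotient: target over free starting material times free reagent, each free amount taken as charge minus target. The last winter reading puts it at 26.8 M⁻¹.

**The options.** Birch leaves 77.4% of starting material and 1.27 equivalents of reagent to share out, so the quotient regrows 17.6% of target, for a total of 40.2%. Maple reckons to 41.0%, which I could not part from birch. Target climbing back after the removal is the thing to watch.

**Weak link.** The last reading is still falling, so I reforged the quotient on the peak reading: 31.7 M⁻¹, which moves birch to 42.3%.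

**The forecast.** It gave 25.1% now, 17% after cedar, 25.5% after birch, and chose alder: "Alder feeds fresh starting material to the remaining reagent". On birch it stands apart from my reckoning.

**The result.** The flask gave 25.1% now, 21.6% after cedar and 37.9% after birch. The best option was birch, bringing 13 percentage points, against 10 points for maple and 4.2 points for alder.

    target ⇌ isomer of the product (K = 0.510, k = 0.00559 s⁻¹)
    starting material + reagent ⇌ target (K = 75.0 M⁻¹, k = 0.0361 M⁻¹ s⁻¹)
    second substrate + reagent ⇌ second product (K = 33.0 M⁻¹, k = 0.00317 M⁻¹ s⁻¹)
    2 starting material → homo dimer (k = 4.58 × 10⁻⁴ M⁻¹ s⁻¹)

**The neighbour.** Counted on the free amounts of the flask at 150 min, the quotient stands at 80.0 M⁻¹. For the neighbour with 2.50 equiv of reagent, my winter quotient gives 36.4% of target. That neighbour holds 34.9% of target, with 45% of its starting material and 39% of its reagent free, a quotient of 78.7 M⁻¹.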